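**Plan**

- Cuts: the eleven O–benzyl bonds. Then the upper interflavan bond C4(epiafzelechin)–C8(epicatechin), cut together with the C3–OH of the top unit, which is traced to a C3–C4 oxirane. The oxirane goes back through a bromohydrin to a (2S)-flav-3-ene, and that to a chromone plus an arylboronic acid (C2–aryl bond). The lower C4–C8 bond is cut to an epicatechin C4 electrophile and catechin.
- Forward: the benzylated epicatechin-(4β→8)-catechin dimer is made from the two natural flavan-3-ols. The top unit is carried as chromone → flavanone → 2H-chromene → bromohydrin and is never a flavan-3-ol before the union. Its oxirane is then opened by C8 of the dimer, and hydrogenolysis finishes.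
- Stereochemistry: the five centres of the lower two units come from the chiral pool, plus anti attack on the C4 cation (4β). Top C2 comes from a ligand-controlled conjugate addition. Top C3 and C4 are relayed from C2: bromine adds anti to the aryl group, the oxirane closes with inversion at C3 (oxygen cis to the aryl group), and the arene opens it anti at C4.
- Enabling feature: in the pyran (C) ring of the epiafzelechin unit the C3–OH and the C4–aryl bond are vicinal and trans, and C4 is benzylic to the phloroglucinol A ring (C4a), whose oxygens at C5, C7 and O1 stabilise positive charge at C4. This is the retron of an anti Friedel–Crafts opening of a C3–C4 oxirane by the free C8–H of the middle unit.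

Key step: step 11

Assumption: the Pd/(R)-t-BuPyOx conjugate addition in step 7 is taken, by analogy with the sense known for cyclic enones, to give the (2S)-flavanone; if a trial run shows the opposite sense, the (S)-ligand is used.

**Route**

Step 1
Reactants: 1 (+)-catechin
Product: 2 5,7,3′,4′-tetra-O-benzyl-(+)-catechin
Conditions: BnBr (4.4 equiv), K2CO3, DMF, 0 °C to rt
Reagents that add atoms: benzyl bromide BrCc1ccccc1
Why: Williamson etherification of the four phenols, which are far more acidic than the secondary 3-OH, so the 3-OH stays free and no stereocenter is touched.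

Step 2
Reactants: 3 (−)-epicatechin
Product: 4 5,7,3′,4′-tetra-O-benzyl-(−)-epicatechin
Conditions: BnBr (4.4 equiv), K2CO3, DMF, 0 °C to rt
Reagents that add atoms: benzyl bromide BrCc1ccccc1
Why: Williamson etherification of the four phenols as in step 1, with the 3-OH left free and no stereocenter touched.

Step 3
Reactants: 4 5,7,3′,4′-tetra-O-benzyl-(−)-epicatechin
Product: 5 (2R,3R,4S)-5,7-bis(benzyloxy)-2-[3,4-bis(benzyloxy)phenyl]-4-(2-ethoxyethoxy)chroman-3-ol
Conditions: DDQ (2 equiv), 2-ethoxyethanol (5 equiv), CH2Cl2, rt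
Reagents that add atoms: 2-ethoxyethanol CCOCCO
Why: DDQ benzylic oxidation (hydride abstraction at C4 to the A-ring-stabilised cation) with capture by the alcohol trans to the 3-OH should give the 4β-ether, as established for benzylated epicatechin.

Step 4
Reactants: 5 (2R,3R,4S)-5,7-bis(benzyloxy)-2-[3,4-bis(benzyloxy)phenyl]-4-(2-ethoxyethoxy)chroman-3-ol; 2 5,7,3′,4′-tetra-O-benzyl-(+)-catechin (3 equiv, excess recovered)
Product: 6 5,7,3′,4′-tetra-O-benzyl-(−)-epicatechin-(4β→8)-5,7,3′,4′-tetra-O-benzyl-(+)-catechin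
Conditions: TMSOTf (20 mol %), CH2Cl2, −78 °C; sat. NaHCO3
Reagents that add atoms: none
Why: Lewis acid-mediated Friedel–Crafts interflavan coupling, in which the C4 cation from 5 is attacked by C8 of 2 on the face anti to the 3-OH and the 2-aryl group, which should set the new C4 centre as 4β (3,4-trans).

Step 5
Reactants: 7 2′,4′,6′-trihydroxyacetophenone
Product: 8 1-[2,4-bis(benzyloxy)-6-hydroxyphenyl]ethanone
Conditions: BnBr (2.1 equiv), K2CO3, DMF, rt
Reagents that add atoms: benzyl bromide BrCc1ccccc1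
Why: Williamson etherification in which the phenol hydrogen-bonded to the carbonyl group is the least reactive and should remain free.

Step 6
Reactants: 8 1-[2,4-bis(benzyloxy)-6-hydroxyphenyl]ethanone
Product: 10 5,7-bis(benzyloxy)-4H-chromen-4-one, via enaminone 9 (not isolated)
Conditions: DMF-DMA, toluene, 100 °C; then p-TsOH·H2O (10 mol %), CH2Cl2, 40 °C
Reagents that add atoms: N,N-dimethylformamide dimethyl acetal COC(OC)N(C)C
Why: enaminone formation followed by acid-catalysed oxa-Michael cyclisation and loss of dimethylamine is the standard chromone synthesis from 2-hydroxyacetophenones.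

Step 7
Reactants: 10 5,7-bis(benzyloxy)-4H-chromen-4-one; 11 4-(benzyloxy)phenylboronic acid
Product: 12 (2S)-5,7-bis(benzyloxy)-2-[4-(benzyloxy)phenyl]chroman-4-one
Conditions: Pd(OCOCF3)2 (5 mol %), (R)-t-BuPyOx (6 mol %), NH4PF6 (30 mol %), H2O (5 equiv), ClCH2CH2Cl, 60 °C
Reagents that add atoms: none
Why: Pd(II)/pyridine–oxazoline-catalysed asymmetric conjugate addition of an arylboronic acid to a chromone, in which the ligand selects the enone face for aryl–Pd insertion and so sets C2.

Step 8
Reactants: 12 (2S)-5,7-bis(benzyloxy)-2-[4-(benzyloxy)phenyl]chroman-4-one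
Product: 13 (2S,4S)-5,7-bis(benzyloxy)-2-[4-(benzyloxy)phenyl]chroman-4-ol
Conditions: NaBH4, THF/MeOH, 0 °C to rt
Reagents that add atoms: none
Why: borohydride reduction of the ketone with axial hydride delivery should give the 2,4-cis alcohol, whose C4 configuration is erased in the next step.

Step 9
Reactants: 13 (2S,4S)-5,7-bis(benzyloxy)-2-[4-(benzyloxy)phenyl]chroman-4-ol
Product: 15 (2S)-5,7-bis(benzyloxy)-2-[4-(benzyloxy)phenyl]-2H-chromene, via 4-mesylate 14 (not isolated)
Conditions: MsCl (1.3 equiv), Et3N (4 equiv), CH2Cl2, −20 °C to rt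
Reagents that add atoms: none
Why: sulfonylation and elimination of an activated benzylic alcohol under basic conditions should give the flav-3-ene without touching C2, the excess base suppressing cation–arene dimerisation.

Step 10
Reactants: 15 (2S)-5,7-bis(benzyloxy)-2-[4-(benzyloxy)phenyl]-2H-chromene
Product: 16 (2R,3S,4R)-5,7-bis(benzyloxy)-2-[4-(benzyloxy)phenyl]-3-bromochroman-4-ol
Conditions: NBS (1.05 equiv), NaHCO3, THF/H2O (4:1), 0 °C, dark
Reagents that add atoms: N-bromosuccinimide O=C1CCC(=O)N1Br; water O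
Why: bromohydrin formation, in which Br+ should add to C3 on the face anti to the 2-aryl group and water should capture the benzylic C4 cation anti to bromine (2,3-trans-3,4-trans), as known for electron-rich 2H-chromenes.

Step 11
Reactants: 16 (2R,3S,4R)-5,7-bis(benzyloxy)-2-[4-(benzyloxy)phenyl]-3-bromochroman-4-ol; 6 5,7,3′,4′-tetra-O-benzyl-(−)-epicatechin-(4β→8)-5,7,3′,4′-tetra-O-benzyl-(+)-catechin (1.5 equiv, excess recovered)
Product: 18 5,7,4′-tri-O-benzyl-(−)-epiafzelechin-(4β→8)-5,7,3′,4′-tetra-O-benzyl-(−)-epicatechin-(4β→8)-5,7,3′,4′-tetra-O-benzyl-(+)-catechin, via cis-oxirane 17 (not isolated)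
Conditions: NaH (1.2 equiv), THF, 0 °C; cannula filtration, dilution with CH2Cl2; then dropwise to 6 and BF3·OEt2 (20 mol %), CH2Cl2, −78 °C; sat. NaHCO3
Reagents that add atoms: none
Why: Proposed new method: NaH closes the trans-bromohydrin to oxirane 17 by intramolecular SN2 at C3 (3-exo-tet, inversion, so the oxygen ends up cis to the 2-aryl group); BF3 then lengthens the benzylic C4–O bond, which is ortho/para to the C5, C7 and O1 oxygens of the A ring, until C8 of the upper unit of 6 attacks C4 in a Friedel–Crafts step and rearomatises with release of the 3-OH. The closest known reactions are the Lewis acid-mediated Friedel–Crafts opening of aryl oxiranes by electron-rich arenes and the TMSOTf coupling of 4-alkoxyflavan-3-ols with flavan nucleophiles, which passes through the same C4 cation; new here is that ring strain replaces the 4-alkoxy leaving group and that the 3-hydroxyl is created in the same operation. No ring of the product is closed in this step, only the transient oxirane; C3 is fixed by the invertive oxirane closure and C4 by attack on the face opposite to both the oxirane oxygen and the 2-aryl group, a trans-diaxial opening that should give the 2,3-cis-3,4-trans (4β) arrangement. The step needs C8 selectivity over C6 of either unit of 6, which the known preference of benzylated flavan dimers for reaction at C8 of their upper unit should secure, and it needs capture of the cation by 6 instead of by a second molecule of 17, which slow inverse addition to excess 6 at −78 °C addresses. A 1,2-hydride shift to the flavan-3-one should be disfavoured because the C3–H bond is pseudoequatorial and poorly aligned with the empty orbital at C4, and O-alkylation by the free 3-hydroxyls of 6 is reversible under the Lewis acid.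

Step 12
Reactants: 18 5,7,4′-tri-O-benzyl-(−)-epiafzelechin-(4β→8)-5,7,3′,4′-tetra-O-benzyl-(−)-epicatechin-(4β→8)-5,7,3′,4′-tetra-O-benzyl-(+)-catechin
Product: 19 (−)-epiafzelechin-(4β→8)-(−)-epicatechin-(4β→8)-(+)-catechin (CNP0158921.1)
Conditions: H2 (1 atm), 20 % Pd(OH)2/C, THF/MeOH/H2O, rt
Reagents that add atoms: none
Why: heterogeneous hydrogenolysis of the eleven benzyl ethers under neutral conditions should leave the C–C interflavan bonds and all eight stereocenters untouched.

**Compound list**

1 | (+)-catechin, (2R,3S) | c1c(O)cc(O)c2c1O[C@H](c1ccc(O)c(O)c1)[C@@H](O)C2 | starting material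
2 | 5,7,3′,4′-tetra-O-benzyl-(+)-catechin | c1c(OCc3ccccc3)cc(OCc3ccccc3)c2c1O[C@H](c1ccc(OCc3ccccc3)c(OCc3ccccc3)c1)[C@@H](O)C2 | intermediate
3 | (−)-epicatechin, (2R,3R) | c1c(O)cc(O)c2c1O[C@H](c1ccc(O)c(O)c1)[C@H](O)C2 | starting material
4 | 5,7,3′,4′-tetra-O-benzyl-(−)-epicatechin | c1c(OCc3ccccc3)cc(OCc3ccccc3)c2c1O[C@H](c1ccc(OCc3ccccc3)c(OCc3ccccc3)c1)[C@H](O)C2 | intermediate
5 | (2R,3R,4S)-5,7-bis(benzyloxy)-2-[3,4-bis(benzyloxy)phenyl]-4-(2-ethoxyethoxy)chroman-3-ol (4β-ether) | c1c(OCc3ccccc3)cc(OCc3ccccc3)c2c1O[C@H](c1ccc(OCc3ccccc3)c(OCc3ccccc3)c1)[C@H](O)[C@H]2OCCOCC | intermediate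
6 | 5,7,3′,4′-tetra-O-benzyl-(−)-epicatechin-(4β→8)-5,7,3′,4′-tetra-O-benzyl-(+)-catechin | c1c(OCc3ccccc3)cc(OCc3ccccc3)c2c1O[C@H](c1ccc(OCc3ccccc3)c(OCc3ccccc3)c1)[C@H](O)[C@H]2c1c(OCc3ccccc3)cc(OCc3ccccc3)c2c1O[C@H](c1ccc(OCc3ccccc3)c(OCc3ccccc3)c1)[C@@H](O)C2 | intermediate
7 | 2′,4′,6′-trihydroxyacetophenone | CC(=O)c1c(O)cc(O)cc1O | starting material
8 | 1-[2,4-bis(benzyloxy)-6-hydroxyphenyl]ethanone | CC(=O)c1c(O)cc(OCc2ccccc2)cc1OCc1ccccc1 | intermediate
9 | (E)-1-[2,4-bis(benzyloxy)-6-hydroxyphenyl]-3-(dimethylamino)prop-2-en-1-one | CN(C)/C=C/C(=O)c1c(O)cc(OCc2ccccc2)cc1OCc1ccccc1 | intermediate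
10 | 5,7-bis(benzyloxy)-4H-chromen-4-one | O=c1ccoc2cc(OCc3ccccc3)cc(OCc3ccccc3)c12 | intermediate
11 | 4-(benzyloxy)phenylboronic acid | OB(O)c1ccc(OCc2ccccc2)cc1 | starting material
12 | (2S)-5,7-bis(benzyloxy)-2-[4-(benzyloxy)phenyl]chroman-4-one | c5ccccc5COc1ccc([C@H]2Oc3cc(OCc5ccccc5)cc(OCc5ccccc5)c3C(=O)C2)cc1 | intermediate
13 | (2S,4S)-5,7-bis(benzyloxy)-2-[4-(benzyloxy)phenyl]chroman-4-ol | c5ccccc5COc1ccc([C@H]2Oc3cc(OCc5ccccc5)cc(OCc5ccccc5)c3[C@@H](O)C2)cc1 | intermediate
14 | (2S,4S)-5,7-bis(benzyloxy)-2-[4-(benzyloxy)phenyl]chroman-4-yl methanesulfonate | c5ccccc5COc1ccc([C@H]2Oc3cc(OCc5ccccc5)cc(OCc5ccccc5)c3[C@@H](OS(C)(=O)=O)C2)cc1 | intermediate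
15 | (2S)-5,7-bis(benzyloxy)-2-[4-(benzyloxy)phenyl]-2H-chromene | c5ccccc5COc1ccc([C@H]2Oc3cc(OCc5ccccc5)cc(OCc5ccccc5)c3C=C2)cc1 | intermediate
16 | (2R,3S,4R)-5,7-bis(benzyloxy)-2-[4-(benzyloxy)phenyl]-3-bromochroman-4-ol (Br trans, OH cis to the 2-aryl group) | c5ccccc5COc1ccc([C@H]2Oc3cc(OCc5ccccc5)cc(OCc5ccccc5)c3[C@@H](O)[C@@H]2Br)cc1 | intermediate
17 | (2R)-5,7-bis(benzyloxy)-2-[4-(benzyloxy)phenyl]-3,4-epoxychroman, oxirane oxygen cis to the 2-aryl group | c5ccccc5COc1ccc([C@H]2Oc3cc(OCc5ccccc5)cc(OCc5ccccc5)c3[C@H]4O[C@@H]24)cc1 | intermediate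
18 | 5,7,4′-tri-O-benzyl-(−)-epiafzelechin-(4β→8)-5,7,3′,4′-tetra-O-benzyl-(−)-epicatechin-(4β→8)-5,7,3′,4′-tetra-O-benzyl-(+)-catechin | c5ccccc5COc1ccc([C@H]2Oc3cc(OCc5ccccc5)cc(OCc5ccccc5)c3[C@H](c3c(OCc5ccccc5)cc(OCc5ccccc5)c4c3O[C@H](c3ccc(OCc5ccccc5)c(OCc5ccccc5)c3)[C@H](O)[C@H]4c3c(OCc5ccccc5)cc(OCc5ccccc5)c4c3O[C@H](c3ccc(OCc5ccccc5)c(OCc5ccccc5)c3)[C@@H](O)C4)[C@H]2O)cc1 | intermediate
19 | (−)-epiafzelechin-(4β→8)-(−)-epicatechin-(4β→8)-(+)-catechin (CNP0158921.1) | Oc1ccc([C@H]2Oc3cc(O)cc(O)c3[C@H](c3c(O)cc(O)c4c3O[C@H](c3ccc(O)c(O)c3)[C@H](O)[C@H]4c3c(O)cc(O)c4c3O[C@H](c3ccc(O)c(O)c3)[C@@H](O)C4)[C@H]2O)cc1 | target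

**Totals**

Total step count: 12. Longest linear sequence: 8 steps (steps 5 to 12, from 2′,4′,6′-trihydroxyacetophenone).

**Steps most likely to fail, with fallbacks**

Step 11 (proposed new method). What may go wrong: ionisation of the oxirane before it meets the nucleophile, leading to self-condensation through its own A ring or a hydride shift to the 3-ketone, or attack at C6 instead of C8. The fallback sets out from 16 and comes back at 18, and it replaces the direct oxirane arylation by the established leaving-group coupling. Treatment of 16 with K2CO3 in 2-ethoxyethanol should pass through the same oxirane and open it with the solvent at C4, giving the storable 4β-ether (2R,3R,4S)-5,7-bis(benzyloxy)-2-[4-(benzyloxy)phenyl]-4-(2-ethoxyethoxy)chroman-3-ol F1. TMSOTf-catalysed condensation of F1 with 6 (CH2Cl2, −78 °C) should then give 18.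

Step 10. What may go wrong: delivery of bromine syn to the 2-aryl group, competing bromination of the A ring at C6 or C8, or ionisation of the benzylic hydroxyl during isolation. The fallback sets out from 15 and comes back at 18, and it avoids halonium chemistry altogether. Hydroboration–oxidation of 15 (BH3·THF; NaOH, H2O2) should place the hydroxyl at C3 anti to the aryl group and give 5,7,4′-tri-O-benzyl-(+)-afzelechin F2. Periodinane oxidation (DMP) should give the flavan-3-one (2R)-5,7-bis(benzyloxy)-2-[4-(benzyloxy)phenyl]chroman-3-one F3. L-Selectride reduction from the face opposite to the aryl group should give 5,7,4′-tri-O-benzyl-(−)-epiafzelechin F4. DDQ oxidation in the presence of 2-ethoxyethanol should then give the ether F1 described above, which is coupled with 6 under TMSOTf to 18.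

Step 7. What may go wrong: slow carbopalladation of the electron-rich chromone with competing protodeboronation of the boronic acid, or insufficient enantiofacial control. The fallback sets out from 8 and comes back at 13, and it replaces the asymmetric C–C bond formation by a resolution. Claisen–Schmidt condensation of 8 with 4-(benzyloxy)benzaldehyde (KOH, EtOH) should give the chalcone (E)-1-[2,4-bis(benzyloxy)-6-hydroxyphenyl]-3-[4-(benzyloxy)phenyl]prop-2-en-1-one F5. NaOAc in refluxing ethanol should close it to the racemic flavanone rac-5,7-bis(benzyloxy)-2-[4-(benzyloxy)phenyl]chroman-4-one F6. Kinetic resolution by asymmetric transfer hydrogenation (RuCl(p-cymene)[(S,S)-TsDPEN], HCO2H/Et3N) should reduce only the (2S)-enantiomer, to 13, while the remaining (2R)-ketone is re-racemised with base and recycled.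

Further compounds
F1 | step 11 | (2R,3R,4S)-5,7-bis(benzyloxy)-2-[4-(benzyloxy)phenyl]-4-(2-ethoxyethoxy)chroman-3-ol | c5ccccc5COc1ccc([C@H]2Oc3cc(OCc5ccccc5)cc(OCc5ccccc5)c3[C@H](OCCOCC)[C@H]2O)cc1
F2 | step 10 | 5,7,4′-tri-O-benzyl-(+)-afzelechin, (2R,3S) | c5ccccc5COc1ccc([C@H]2Oc3cc(OCc5ccccc5)cc(OCc5ccccc5)c3C[C@@H]2O)cc1
F3 | step 10 | (2R)-5,7-bis(benzyloxy)-2-[4-(benzyloxy)phenyl]chroman-3-one | c5ccccc5COc1ccc([C@H]2Oc3cc(OCc5ccccc5)cc(OCc5ccccc5)c3CC2=O)cc1
F4 | step 10 | 5,7,4′-tri-O-benzyl-(−)-epiafzelechin, (2R,3R) | c5ccccc5COc1ccc([C@H]2Oc3cc(OCc5ccccc5)cc(OCc5ccccc5)c3C[C@H]2O)cc1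
F5 | step 7 | (E)-1-[2,4-bis(benzyloxy)-6-hydroxyphenyl]-3-[4-(benzyloxy)phenyl]prop-2-en-1-one | O=C(/C=C/c1ccc(OCc2ccccc2)cc1)c1c(O)cc(OCc2ccccc2)cc1OCc1ccccc1
F6 | step 7 | rac-5,7-bis(benzyloxy)-2-[4-(benzyloxy)phenyl]chroman-4-one | O=C1CC(c2ccc(OCc3ccccc3)cc2)Oc2cc(OCc3ccccc3)cc(OCc3ccccc3)c12
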